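# Proposed synthesis of ebenfuran IV: a boronate 1,2-shift places ring B on C2 and the formyl carbon on C3

## The problem

Ebenfuran IV (19) is an achiral 2-arylbenzofuran in which C2 carries a 4-hydroxy-2-methoxyphenyl group (ring B), C3 a formyl group, C4 a free hydroxyl, C5 a prenyl group and C6 a methoxy group, so that the benzo ring (ring A) keeps only one hydrogen, at C7. It has no stereocentre and the prenyl alkene has no geometry, which makes the task one of regiochemistry alone. Ring A is a phloroglucinol pattern whose two exocyclic oxygens (at C4 and C6) must end up different with the prenyl group between them, and its C7 is electron-rich enough to compete with C3 in any ordinary electrophilic substitution. The prenyl alkene does not tolerate strong protic acid, which hydrates it or closes it onto a free C4 hydroxyl as a chroman. The electron-rich aldehyde is open to Dakin-type oxidation, and both phenols must stay masked through the organometallic steps. The C4 oxygen lies peri to the C3 carbonyl and is flanked on its other side by the prenyl group, which gives a handle to tell it from the C6 oxygen at the very end. The feature that makes the key step possible is the C2=C3 bond of the furan, a cyclic enol ether in which the hydrogen on C2 (alpha to O1) is the most acidic one and C3 is the most nucleophilic carbon. A benzofuran that is bare at C2 and C3 can therefore take ring B at C2 as a nucleophile-derived group and the formyl carbon at C3 as an electrophile in a single operation.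

## Retrosynthesis

19 from 18. The last disconnection cuts only O-C bonds: the methyl ether at C4 and the methoxymethyl (MOM) acetal at C4' of ring B. Carrying both ring A oxygens as methyl ethers keeps every ring A intermediate symmetric until the furan exists. Differentiating the C4 oxygen from the C6 oxygen earlier would make the ortho-formylation ambiguous. Compound 18 has the full skeleton but no free phenol. The forward step must cleave one of three aryl methyl ethers. The C4 methoxy group is singled out because it is squeezed between the prenyl group and C3a, is twisted out of the ring plane, and can share a boron Lewis acid with the peri carbonyl oxygen. The same Lewis acid removes the acetal.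

18 from 9, 12 and 13. The C2-C1' bond and the bond from C3 to the formyl carbon are cut together. The neighbouring cuts are worse. A cross-coupling at C2 followed by formylation leaves C3 to compete with C7 in an electrophilic substitution. Closing the furan from a diarylalkyne pushes either the prenyl group or the oxidation level of the C3 carbon into late steps. The double cut leaves benzofuran 9 (bare at C2 and C3), ring B pinacol boronate 12 and chloroiminium salt 13, a one-carbon electrophile already at the aldehyde oxidation level. The forward reaction must lithiate 9 at C2 (14), form borate 15, direct 13 to C3 with migration of ring B from boron to C2 (16), and rearomatise by oxidation of the C2-B bond and loss of water from hemiketal 17.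

9 from 8, 7 and 6. The furan is cut at O1-C2, then at C2=C3 (C2 from a methoxymethylene ylide) and at C3-C3a (an ortho-formyl group). This leads through enol ether 8 and salicylaldehyde 7 to phenol 6. Cyclodehydration of an aryloxyacetaldehyde acetal would be one step shorter but needs strong acid that the prenyl group would not survive. Phenol 6 has lost the whole furan and is symmetric, so ortho-formylation can give only one product. Ring closure of 8 needs no more than catalytic acid.

6 from 5, 3, 2 and 1. The C5-CH2 bond to the prenyl group is cut. Electrophilic or Claisen-type prenylation of a phloroglucinol ether would scatter the group over oxygen and several ring carbons. In silyl ether 2 the only C-H flanked by two methoxy groups is the future C5, so aryllithium 4 forms there and is allylated by prenyl bromide 3 to give 5. Desilylation gives 6, and 2 comes from commercial 3,5-dimethoxyphenol 1 in one step. The forward sequence needs a silyl group bulky enough neither to direct lithiation nor to migrate.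

12 from 11 and 10. The C-B bond of 12 is cut back to aryl bromide 11, and the acetal O-C bond of 11 to commercial 4-bromo-3-methoxyphenol 10. A silyl ether on ring B would be less safe in the basic oxidative work-up of the key step. The MOM acetal has only to survive palladium catalysis, the borate chemistry and that work-up, and then leave in the final Lewis-acid step.

## Roads not taken

Alternative 1: Ring A is cut at C4-C5, C6-C7 and C3a-C4, so that a Danheiser benzannulation would build the benzo ring onto a preformed furan. The precursors would be the diazo ketone methyl 5-(2-diazoacetyl)-2-[2-methoxy-4-(triisopropylsilyloxy)phenyl]furan-3-carboxylate A1 and the alkoxyalkyne 1-methoxy-5-methylhex-4-en-1-yne A2. Photochemical Wolff rearrangement of A1 should give the furylketene methyl 2-[2-methoxy-4-(triisopropylsilyloxy)phenyl]-5-(2-oxoethenyl)furan-3-carboxylate A3. Ketene A3 should add to A2 in a [2+2] sense. Four-electron ring opening, six-electron closure onto the free furan carbon and tautomerisation would then give methyl 4-hydroxy-6-methoxy-2-[2-methoxy-4-(triisopropylsilyloxy)phenyl]-5-(3-methylbut-2-enyl)-1-benzofuran-3-carboxylate A4. The merits are real. The polarity of A2 fixes prenyl at C5 and methoxy at C6. The C4 oxygen of A4 emerges as a free phenol already distinguished from the C6 methoxy group, which is better than the chosen plan because no selective demethylation is needed. The weak points lie elsewhere. A1 is a tetrasubstituted furan that needs its own multistep synthesis and a diazo transfer. A2 is a sensitive alkoxyalkyne that must carry the prenyl alkene through UV irradiation beside the reactive ketene A3. The closing bond forms peri to the ester. A4 is at the ester oxidation level, so reduction, reoxidation and desilylation would follow. The chosen plan reaches the aldehyde oxidation level directly and is several steps shorter. In return it accepts a late demethylation of 18 that relies on chelation and hindrance.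

Alternative 2: The furan is cut at O1-C2 and at the bond between C3 and its exocyclic carbon, the reverse of a PtCl2-catalysed carboalkoxylation. The precursor would be the diarylalkyne {4-[(2,6-bis(methoxymethoxy)-4-methoxyphenyl)ethynyl]-3-methoxyphenoxy}tri(propan-2-yl)silane A5. PtCl2 would activate the alkyne of A5, one acetal oxygen would add to the alkyne carbon that bears ring B, and its methoxymethyl group would shift to the neighbouring carbon. This should give 6-methoxy-3-(methoxymethyl)-4-(methoxymethoxy)-2-[2-methoxy-4-(triisopropylsilyloxy)phenyl]-1-benzofuran A6. This is a catalytic reaction of a known type. The two acetal oxygens on ring A of A5 are equivalent, so there is no question which one closes. The C4 oxygen of A6 ends as an acetal, so the endgame would need only mild acid and no boron Lewis acid. In precedent and in the final deprotection this road is better than the chosen plan. Its weakness for this target is that A6 lacks the prenyl group. It would have to be introduced at C5 by late metalation in competition with C7 and with the benzylic CH2OMe position. The C3 carbon of A6 arrives as an ether and must be oxidised to the aldehyde on an electron-rich skeleton, with a prenyl alkene present if the order is reversed. Against this the chosen plan installs the prenyl group first on a symmetric phenol and needs no redox adjustment at C3.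

Alternative 3: The furan is cut at O1-C7a and C3-C3a, the reverse of an aryne annulation with an iodonium ylide. Fluoride should convert the silyl triflate 3,5-dimethoxy-4-(3-methylbut-2-enyl)-2-(trimethylsilyl)phenyl trifluoromethanesulfonate A7 into the aryne 1,2-didehydro-3,5-dimethoxy-4-(3-methylbut-2-enyl)benzene A8. Its partner would be the phenyliodonium ylide of methyl 3-[2-methoxy-4-(methoxymethoxy)phenyl]-3-oxopropanoate A9. The ketone enolate oxygen of A9 should add to A8 at the aryne carbon remote from the methoxy group. The aryl anion so formed should close onto the ylide carbon with loss of the hypervalent iodine leaving group. The product would be methyl 4,6-dimethoxy-2-[2-methoxy-4-(methoxymethoxy)phenyl]-5-(3-methylbut-2-enyl)-1-benzofuran-3-carboxylate A10. The ring-forming step belongs to a known reaction type and its regiochemistry follows from the polarisation of a 3-methoxyaryne such as A8. In precedent it is stronger than the chosen key step, and it would start from the same phenol 6. The cost is in the precursors and the oxidation level. A7 needs bromination, silylation, silyl migration and triflation from 6. A9 needs a keto ester synthesis and ylide formation. A10 is again an ester, two redox steps away from 18, after which the same demethylation follows. The chosen plan reaches 18 about four steps sooner and at the correct oxidation level. It pays for this with a key step that has no direct precedent.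

Key step: step 9

Assumption: intermediates 16 and 17 are transient racemic mixtures of diastereomers and enol ether 8 is an E/Z mixture; these elements vanish on aromatisation, so their SMILES carry no stereodescriptors, and the target has no stereocentre.

## Route

Step 1
Reactants: 1 3,5-dimethoxyphenol
Product: 2 (3,5-dimethoxyphenoxy)tri(propan-2-yl)silane
Conditions: NaH, THF, 0 °C; TIPSCl, 0 °C to rt
Reagents that add atoms: chlorotri(propan-2-yl)silane (TIPSCl), CC(C)[Si](Cl)(C(C)C)C(C)C
Why: O-silylation of the phenoxide formed with NaH; the bulky silyl ether is stable to n-BuLi, is a poor ortho-director and shields C2 and C6 in the next step.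

Step 2
Reactants: 2 (3,5-dimethoxyphenoxy)tri(propan-2-yl)silane; 3 1-bromo-3-methylbut-2-ene (prenyl bromide)
Product: 5 [3,5-dimethoxy-4-(3-methylbut-2-enyl)phenoxy]tri(propan-2-yl)silane, via aryllithium 4 (not isolated)
Conditions: n-BuLi, THF, 0 °C to rt; CuI (10 mol %), 3, −78 °C to rt
Reagents that add atoms: none
Why: Directed ortho-metalation at the only C-H flanked by two methoxy groups, then copper-catalysed allylic substitution at the primary carbon of 3; SN2' attack would have to build a quaternary carbon next to a di-ortho-substituted ring.

Step 3
Reactants: 5 [3,5-dimethoxy-4-(3-methylbut-2-enyl)phenoxy]tri(propan-2-yl)silane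
Product: 6 3,5-dimethoxy-4-(3-methylbut-2-enyl)phenol
Conditions: TBAF, THF, 0 °C
Reagents that add atoms: none
Why: Fluoride-induced cleavage of the aryl silyl ether, driven by Si-F bond formation and neutral towards the prenyl alkene.

Step 4
Reactants: 6 3,5-dimethoxy-4-(3-methylbut-2-enyl)phenol
Product: 7 6-hydroxy-2,4-dimethoxy-3-(3-methylbut-2-enyl)benzaldehyde
Conditions: MgCl2, Et3N, (CH2O)n, MeCN, reflux; cold dilute aq. HCl
Reagents that add atoms: paraformaldehyde (as formaldehyde), C=O
Why: Magnesium-mediated ortho-formylation (Casnati–Skattebøl reaction): the phenoxide held on the magnesium ion of MgCl2 delivers formaldehyde to the ortho carbon, the two ortho positions of 6 are equivalent and the para position is blocked; a second formaldehyde oxidises the benzylic alkoxide by hydride transfer.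

Step 5
Reactants: 7 6-hydroxy-2,4-dimethoxy-3-(3-methylbut-2-enyl)benzaldehyde
Product: 8 3,5-dimethoxy-2-(2-methoxyethenyl)-4-(3-methylbut-2-enyl)phenol (E/Z mixture)
Conditions: Ph3P(CH2OMe)Cl (3 equiv), KOt-Bu (4 equiv), THF, 0 °C to rt
Reagents that add atoms: (methoxymethyl)triphenylphosphonium chloride, COC[P+](c1ccccc1)(c1ccccc1)c1ccccc1.[Cl-]
Why: Wittig methoxymethylenation; one equivalent of base is consumed by the phenol, hence the excess of ylide, and the alkene geometry is irrelevant because both isomers cyclise in step 6.

Step 6
Reactants: 8 3,5-dimethoxy-2-(2-methoxyethenyl)-4-(3-methylbut-2-enyl)phenol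
Product: 9 4,6-dimethoxy-5-(3-methylbut-2-enyl)-1-benzofuran
Conditions: p-TsOH·H2O (5 mol %), toluene, 80 °C
Reagents that add atoms: none
Why: Acid-catalysed cyclodehydration: the phenol adds 5-exo to the protonated enol ether and the cyclic acetal loses methanol to aromatise; the enol ether is far more basic than the trisubstituted alkene, and the prenyl group has no free ortho hydroxyl to cyclise onto.

Step 7
Reactants: 10 4-bromo-3-methoxyphenol
Product: 11 1-bromo-2-methoxy-4-(methoxymethoxy)benzene
Conditions: NaH, DMF, 0 °C; MOMCl, 0 °C to rt
Reagents that add atoms: chloro(methoxy)methane (MOMCl), COCCl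
Why: O-alkylation of the phenoxide formed with NaH; the acetal tolerates palladium catalysis, the borate chemistry and the oxidative work-up of step 9.

Step 8
Reactants: 11 1-bromo-2-methoxy-4-(methoxymethoxy)benzene
Product: 12 2-[2-methoxy-4-(methoxymethoxy)phenyl]-4,4,5,5-tetramethyl-1,3,2-dioxaborolane
Conditions: B2pin2, Pd(dppf)Cl2 (3 mol %), KOAc, 1,4-dioxane, 90 °C
Reagents that add atoms: bis(pinacolato)diboron, CC1(C)OB(OC1(C)C)B1OC(C)(C)C(C)(C)O1
Why: Miyaura borylation of the aryl bromide; acetate is too weak a base to drive Suzuki coupling of the product with unreacted bromide.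

Step 9
Reactants: 9 4,6-dimethoxy-5-(3-methylbut-2-enyl)-1-benzofuran; 12 2-[2-methoxy-4-(methoxymethoxy)phenyl]-4,4,5,5-tetramethyl-1,3,2-dioxaborolane; 13 (chloromethylidene)dimethylazanium chloride
Product: 18 4,6-dimethoxy-2-[2-methoxy-4-(methoxymethoxy)phenyl]-5-(3-methylbut-2-enyl)-1-benzofuran-3-carbaldehyde, via 2-lithiobenzofuran 14 (not isolated), via lithium borate 15 (not isolated), via boryl iminium adduct 16 (not isolated), via hemiketal 17 (not isolated)
Conditions: n-BuLi (1.0 equiv), THF, −78 °C; 12, −78 °C to rt; 13, MeCN, −40 to 0 °C; NaBO3·4H2O, THF/H2O, 0 °C to rt; AcOH, rt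
Reagents that add atoms: water, O
Why: Proposed new method: n-BuLi removes the furan C2-H of 9 and the resulting 14 adds to the boron of 12 to give borate 15, whose C2=C3 bond is an enol ether made still more nucleophilic by the negative charge on boron. The chloroiminium carbon of 13 attacks C3, and the C2 oxocarbenium character that develops is quenched by 1,2-shift of ring B from boron to C2, so that the bond from C3 to the formyl carbon and the C2-C1' bond form in one event and give 16. NaBO3 then converts C2-B into C2-OH with retention while the formyl carbon is still masked as iminium ion or enamine, hydrolysis gives hemiketal 17, and AcOH dehydrates it through the C2 cation stabilised by O1 and ring B to aromatic 18. The closest known reaction types are the three-component couplings of 2-lithiated indoles or furans with boronic esters and carbon electrophiles through 1,2-metallate rearrangement and the halogen-induced couplings of heteroaryl borates; a chloroiminium electrophile on a benzofuran-2-yl borate has not been shown. No ring closes and no stereocentre survives, since the two sp3 centres of 16 and 17 are lost on aromatisation. The step needs lithiation at C2 and not at C7 or the prenyl CH2, which the acidity alpha to O1 at −78 °C should secure. It also needs attack of 13 at C3 and not at the ipso carbon of ring B or at C7, which the anionic enol ether character of 15, one equivalent of 13 and low temperature should secure.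

Step 10
Reactants: 18 4,6-dimethoxy-2-[2-methoxy-4-(methoxymethoxy)phenyl]-5-(3-methylbut-2-enyl)-1-benzofuran-3-carbaldehyde
Product: 19 4-hydroxy-2-(4-hydroxy-2-methoxyphenyl)-6-methoxy-5-(3-methylbut-2-enyl)-1-benzofuran-3-carbaldehyde (ebenfuran IV)
Conditions: BCl3, CH2Cl2, −78 to 0 °C; cold aq. NaHCO3
Reagents that add atoms: none
Why: Chelation-assisted Lewis-acid dealkylation: BCl3 held by the C3 carbonyl oxygen reaches only the peri C4 methoxy oxygen (seven-membered chelate), which is also the one methoxy group twisted out of plane by its two flanking substituents, and chloride removes its methyl group, while the MOM acetal is cleaved faster still. The C6 and C2' methyl ethers have neither a chelating partner nor this twist, and no protic acid is present before the cold basic quench.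

## Compound list

1 | 3,5-dimethoxyphenol | COc1cc(O)cc(OC)c1 | starting material
2 | (3,5-dimethoxyphenoxy)tri(propan-2-yl)silane | COc1cc(O[Si](C(C)C)(C(C)C)C(C)C)cc(OC)c1 | intermediate
3 | 1-bromo-3-methylbut-2-ene (prenyl bromide) | CC(C)=CCBr | starting material
4 | [2,6-dimethoxy-4-(triisopropylsilyloxy)phenyl]lithium | [Li]c1c(OC)cc(O[Si](C(C)C)(C(C)C)C(C)C)cc1OC | intermediate
5 | [3,5-dimethoxy-4-(3-methylbut-2-enyl)phenoxy]tri(propan-2-yl)silane | COc1cc(O[Si](C(C)C)(C(C)C)C(C)C)cc(OC)c1CC=C(C)C | intermediate
6 | 3,5-dimethoxy-4-(3-methylbut-2-enyl)phenol | COc1cc(O)cc(OC)c1CC=C(C)C | intermediate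
7 | 6-hydroxy-2,4-dimethoxy-3-(3-methylbut-2-enyl)benzaldehyde | COc1cc(O)c(C=O)c(OC)c1CC=C(C)C | intermediate
8 | 3,5-dimethoxy-2-(2-methoxyethenyl)-4-(3-methylbut-2-enyl)phenol (E/Z mixture) | COC=Cc1c(O)cc(OC)c(CC=C(C)C)c1OC | intermediate
9 | 4,6-dimethoxy-5-(3-methylbut-2-enyl)-1-benzofuran | COc1cc2occc2c(OC)c1CC=C(C)C | intermediate
10 | 4-bromo-3-methoxyphenol | COc1cc(O)ccc1Br | starting material
11 | 1-bromo-2-methoxy-4-(methoxymethoxy)benzene | COCOc1ccc(Br)c(OC)c1 | intermediate
12 | 2-[2-methoxy-4-(methoxymethoxy)phenyl]-4,4,5,5-tetramethyl-1,3,2-dioxaborolane | COCOc1ccc(B2OC(C)(C)C(C)(C)O2)c(OC)c1 | intermediate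
13 | (chloromethylidene)dimethylazanium chloride | C[N+](C)=CCl.[Cl-] | starting material
14 | [4,6-dimethoxy-5-(3-methylbut-2-enyl)-1-benzofuran-2-yl]lithium | [Li]c1cc2c(OC)c(CC=C(C)C)c(OC)cc2o1 | intermediate
15 | lithium 2-[4,6-dimethoxy-5-(3-methylbut-2-enyl)-1-benzofuran-2-yl]-2-[2-methoxy-4-(methoxymethoxy)phenyl]-4,4,5,5-tetramethyl-1,3,2-dioxaborolan-2-uide | [Li+].COCOc1ccc([B-]2(c3cc4c(OC)c(CC=C(C)C)c(OC)cc4o3)OC(C)(C)C(C)(C)O2)c(OC)c1 | intermediate
16 | {[4,6-dimethoxy-2-[2-methoxy-4-(methoxymethoxy)phenyl]-5-(3-methylbut-2-enyl)-2-(4,4,5,5-tetramethyl-1,3,2-dioxaborolan-2-yl)-2,3-dihydro-1-benzofuran-3-yl]methylidene}dimethylazanium chloride | C[N+](C)=CC1c2c(OC)c(CC=C(C)C)c(OC)cc2OC1(B1OC(C)(C)C(C)(C)O1)c1ccc(OCOC)cc1OC.[Cl-] | intermediate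
17 | 2-hydroxy-4,6-dimethoxy-2-[2-methoxy-4-(methoxymethoxy)phenyl]-5-(3-methylbut-2-enyl)-2,3-dihydro-1-benzofuran-3-carbaldehyde | O=CC1c2c(OC)c(CC=C(C)C)c(OC)cc2OC1(O)c1ccc(OCOC)cc1OC | intermediate
18 | 4,6-dimethoxy-2-[2-methoxy-4-(methoxymethoxy)phenyl]-5-(3-methylbut-2-enyl)-1-benzofuran-3-carbaldehyde | COCOc1ccc(-c2oc3cc(OC)c(CC=C(C)C)c(OC)c3c2C=O)c(OC)c1 | intermediate
19 | 4-hydroxy-2-(4-hydroxy-2-methoxyphenyl)-6-methoxy-5-(3-methylbut-2-enyl)-1-benzofuran-3-carbaldehyde (ebenfuran IV) | COc1cc(O)ccc1-c1oc2cc(OC)c(CC=C(C)C)c(O)c2c1C=O | target

## Step count and risks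

Total: 10 steps. Longest linear sequence: 8 steps (steps 1 to 6, then 9 and 10). The ring B branch (steps 7 and 8) joins at step 9.

Step 9 (key step, without direct precedent). The most likely failure is attack of the chloroiminium ion at the boron-bearing ipso carbon of ring B instead of C3. Ring B is electron-rich, so this would deliver the formyl carbon to ring B and destroy the borate. Other possible diversions are competing deprotonation at the benzylic, allylic CH2 of the prenyl group, ring opening of hemiketal 17 with reclosure of the phenol onto the formyl carbon before dehydration (which would exchange the roles of the two carbonyl carbons), and peroxide oxidation of the electron-rich aldehyde. Fallback: set out from 14 (generated from 9 as in step 9) and bromide 11 and return at 18. Transmetalation of 14 with ZnCl2 should give chloro[4,6-dimethoxy-5-(3-methylbut-2-enyl)-1-benzofuran-2-yl]zinc F1. Negishi coupling of this with 11 (Pd(OAc)2, SPhos, THF, 60 °C) should give 4,6-dimethoxy-2-[2-methoxy-4-(methoxymethoxy)phenyl]-5-(3-methylbut-2-enyl)-1-benzofuran F2. Vilsmeier–Haack formylation of the latter with salt 13 in DMF, followed by aqueous NaOAc, should then give 18. Both reactions are of known types. The price is that C3, although activated by O1 and by the alkoxyphenyl group, must outcompete C7 in an ordinary electrophilic substitution.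

Step 10. The chelate that singles out the C4 methoxy group is seven-membered, so discrimination between the three methyl ethers may be incomplete. In addition, the freed C4 oxygen could add to the prenyl cation generated by adventitious acid (chroman closure), the alkene could be hydrochlorinated, or the chloromethyl ether released from the acetal could alkylate the electron-rich rings under Lewis acid. Fallback: set out from 18 and return at 19 in two operations. HCl in MeOH at rt removes only the acetal while C4 is still methylated, so no chroman can form. This should give 2-(4-hydroxy-2-methoxyphenyl)-4,6-dimethoxy-5-(3-methylbut-2-enyl)-1-benzofuran-3-carbaldehyde F3. MgI2·OEt2 in toluene/THF at 60 °C should then cleave the methyl ether at C4. This reagent acts only on an ether oxygen that can share the magnesium ion with a carbonyl oxygen, its larger cation fits a seven-membered chelate more easily than boron, and it generates no protic acid.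

Step 6. Protonation of the prenyl alkene (hydration or isomerisation) or acid-induced oligomerisation of the electron-rich benzofuran may compete with loss of methanol. Fallback: a furan construction without acid, setting out from 6 and returning at 9. Ortho-iodination with NIS should give 2-iodo-3,5-dimethoxy-4-(3-methylbut-2-enyl)phenol F4. Sonogashira coupling with ethynyltrimethylsilane (Pd(PPh3)2Cl2, CuI, Et3N) should give 3,5-dimethoxy-4-(3-methylbut-2-enyl)-2-[(trimethylsilyl)ethynyl]phenol F5. TBAF in THF at reflux should then desilylate the alkyne and close the furan 5-endo to give 9.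

Step 5. Olefination may stall because the phenoxide formed by the first equivalent of base donates into an already hindered, di-ortho-substituted aldehyde. Fallback: mask the phenol, setting out from 7 and returning at 9. NaH and MOMCl should give 2,4-dimethoxy-6-(methoxymethoxy)-3-(3-methylbut-2-enyl)benzaldehyde F6. The same Wittig reaction should give 1,3-dimethoxy-4-(2-methoxyethenyl)-5-(methoxymethoxy)-2-(3-methylbut-2-enyl)benzene F7. HCl in MeOH at rt should then remove the acetal and close the furan in one operation.

## Further compounds

F1 | step 9 | chloro[4,6-dimethoxy-5-(3-methylbut-2-enyl)-1-benzofuran-2-yl]zinc | Cl[Zn]c1cc2c(OC)c(CC=C(C)C)c(OC)cc2o1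
F2 | step 9 | 4,6-dimethoxy-2-[2-methoxy-4-(methoxymethoxy)phenyl]-5-(3-methylbut-2-enyl)-1-benzofuran | COCOc1ccc(-c2cc3c(OC)c(CC=C(C)C)c(OC)cc3o2)c(OC)c1
F3 | step 10 | 2-(4-hydroxy-2-methoxyphenyl)-4,6-dimethoxy-5-(3-methylbut-2-enyl)-1-benzofuran-3-carbaldehyde | COc1cc(O)ccc1-c1oc2cc(OC)c(CC=C(C)C)c(OC)c2c1C=O
F4 | step 6 | 2-iodo-3,5-dimethoxy-4-(3-methylbut-2-enyl)phenol | COc1cc(O)c(I)c(OC)c1CC=C(C)C
F5 | step 6 | 3,5-dimethoxy-4-(3-methylbut-2-enyl)-2-[(trimethylsilyl)ethynyl]phenol | COc1cc(O)c(C#C[Si](C)(C)C)c(OC)c1CC=C(C)C
F6 | step 5 | 2,4-dimethoxy-6-(methoxymethoxy)-3-(3-methylbut-2-enyl)benzaldehyde | COCOc1cc(OC)c(CC=C(C)C)c(OC)c1C=O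
F7 | step 5 | 1,3-dimethoxy-4-(2-methoxyethenyl)-5-(methoxymethoxy)-2-(3-methylbut-2-enyl)benzene (E/Z mixture) | COC=Cc1c(OCOC)cc(OC)c(CC=C(C)C)c1OC
A1 | alternative 1 | methyl 5-(2-diazoacetyl)-2-[2-methoxy-4-(triisopropylsilyloxy)phenyl]furan-3-carboxylate | COC(=O)c1cc(C(=O)C=[N+]=[N-])oc1-c1ccc(O[Si](C(C)C)(C(C)C)C(C)C)cc1OC
A2 | alternative 1 | 1-methoxy-5-methylhex-4-en-1-yne | COC#CCC=C(C)C
A3 | alternative 1 | methyl 2-[2-methoxy-4-(triisopropylsilyloxy)phenyl]-5-(2-oxoethenyl)furan-3-carboxylate | COC(=O)c1cc(C=C=O)oc1-c1ccc(O[Si](C(C)C)(C(C)C)C(C)C)cc1OC
A4 | alternative 1 | methyl 4-hydroxy-6-methoxy-2-[2-methoxy-4-(triisopropylsilyloxy)phenyl]-5-(3-methylbut-2-enyl)-1-benzofuran-3-carboxylate | COC(=O)c1c(-c2ccc(O[Si](C(C)C)(C(C)C)C(C)C)cc2OC)oc2cc(OC)c(CC=C(C)C)c(O)c12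
A5 | alternative 2 | {4-[(2,6-bis(methoxymethoxy)-4-methoxyphenyl)ethynyl]-3-methoxyphenoxy}tri(propan-2-yl)silane | COCOc1cc(OC)cc(OCOC)c1C#Cc1ccc(O[Si](C(C)C)(C(C)C)C(C)C)cc1OC
A6 | alternative 2 | 6-methoxy-3-(methoxymethyl)-4-(methoxymethoxy)-2-[2-methoxy-4-(triisopropylsilyloxy)phenyl]-1-benzofuran | COCc1c(-c2ccc(O[Si](C(C)C)(C(C)C)C(C)C)cc2OC)oc2cc(OC)cc(OCOC)c12
A7 | alternative 3 | 3,5-dimethoxy-4-(3-methylbut-2-enyl)-2-(trimethylsilyl)phenyl trifluoromethanesulfonate | COc1cc(OS(=O)(=O)C(F)(F)F)c([Si](C)(C)C)c(OC)c1CC=C(C)C
A8 | alternative 3 | 1,2-didehydro-3,5-dimethoxy-4-(3-methylbut-2-enyl)benzene | COC1=C(CC=C(C)C)C(OC)=CC#C1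
A9 | alternative 3 | phenyliodonium ylide of methyl 3-[2-methoxy-4-(methoxymethoxy)phenyl]-3-oxopropanoate | COC(=O)[C-]([I+]c1ccccc1)C(=O)c1ccc(OCOC)cc1OC
A10 | alternative 3 | methyl 4,6-dimethoxy-2-[2-methoxy-4-(methoxymethoxy)phenyl]-5-(3-methylbut-2-enyl)-1-benzofuran-3-carboxylate | COC(=O)c1c(-c2ccc(OCOC)cc2OC)oc2cc(OC)c(CC=C(C)C)c(OC)c12
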